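**Retrosynthetic overview**
1. Hierochin B 14 comes from ester 12 by functional-group changes only: enoate to allylic alcohol, then O-desilylation.
2. In 12 the methoxy-bearing benzene ring and the dihydrofuran ring are cut together. This gives pyridazinyl homoallyl ether 9 (intramolecular inverse-demand [4+2], then loss of N2 and 2 H).
3. Ether 9 comes from alcohol 4 and chloropyridazine 7 (C7a–O bond by SNAr). Chloropyridazine 7 comes from dichloride 5 and methyl acrylate 6 (site-selective Heck).
4. Alcohol 4 comes from veratraldehyde 1 and vinyl ethylene carbonate 2. One catalytic anti-(hydroxymethyl)allylation sets both stereocentres.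
5. Ring order: the veratryl ring is bought. The carbocycle and the O-heterocycle form together in step 5, and the pyridazine ring is sacrificed there.

Assumption: the (S)-SEGPHOS iridium catalyst is taken to give the (1S,2R)-anti diol; if the sense of induction is the opposite, (R)-SEGPHOS, equally available, is used.

**Step 1**
Reactants: 1 3,4-dimethoxybenzaldehyde; 2 4-vinyl-1,3-dioxolan-2-one (racemic)
Product: 3 (1S,2R)-1-(3,4-dimethoxyphenyl)-2-ethenylpropane-1,3-diol
Conditions: [Ir(cod)Cl]2 (2.5 mol%), (S)-SEGPHOS (5 mol%), 4-chloro-3-nitrobenzoic acid (10 mol%), K3PO4 (5 mol%), i-PrOH (2 equiv), THF, 90 °C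
Reagents that add atoms: none
Why: Iridium-catalysed transfer-hydrogenative carbonyl (hydroxymethyl)allylation (Krische type): the catalyst ionises 2 with loss of CO2 to an (E)-σ-(4-hydroxybut-2-enyl)iridium that adds through its γ-carbon to 1 in a closed chair transition state, which gives the anti relationship, while the ligand fixes the aldehyde face, so C1 (S, future C2) and C2 (R, future C3) are both set here.

**Step 2**
Reactants: 3 (1S,2R)-1-(3,4-dimethoxyphenyl)-2-ethenylpropane-1,3-diol
Product: 4 (1S,2R)-1-(3,4-dimethoxyphenyl)-2-{[(triisopropylsilyl)oxy]methyl}but-3-en-1-ol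
Conditions: TIPSCl (1.05 equiv), imidazole, CH2Cl2, 0 °C to rt
Reagents that add atoms: triisopropylsilyl chloride, CC(C)[Si](Cl)(C(C)C)C(C)C
Why: Sterically controlled silylation, in which the bulky chlorosilane takes only the primary hydroxyl and leaves the secondary benzylic OH free; no stereocentre is touched, and TIPS is chosen because it resists base-induced O-to-O migration and prolonged heating.

**Step 3**
Reactants: 5 3,6-dichloro-4-methoxypyridazine; 6 methyl acrylate
Product: 7 methyl (E)-3-(6-chloro-5-methoxypyridazin-3-yl)prop-2-enoate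
Conditions: Pd2(dba)3 (2 mol%), P(t-Bu)3·HBF4 (8 mol%), Cy2NMe (1.2 equiv), 6 (1.05 equiv), dioxane, 80 °C
Reagents that add atoms: none
Why: Mizoroki–Heck reaction in which oxidative addition should prefer the C6–Cl bond (unhindered, meta to the methoxy donor) over the C3–Cl bond (ortho to and flanked by the donor), and syn-insertion followed by syn-β-hydride elimination gives the E-enoate.

**Step 4**
Reactants: 4 (1S,2R)-1-(3,4-dimethoxyphenyl)-2-{[(triisopropylsilyl)oxy]methyl}but-3-en-1-ol; 7 methyl (E)-3-(6-chloro-5-methoxypyridazin-3-yl)prop-2-enoate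
Product: 9 methyl (E)-3-(6-{[(1S,2R)-1-(3,4-dimethoxyphenyl)-2-{[(triisopropylsilyl)oxy]methyl}but-3-en-1-yl]oxy}-5-methoxypyridazin-3-yl)prop-2-enoate, via potassium alkoxide 8 (not isolated)
Conditions: KHMDS (1.05 equiv), THF, −40 °C; then 7, −40 °C to rt
Reagents that add atoms: none
Why: SNAr (addition–elimination) at the only remaining C–Cl, which is α to a ring nitrogen and conjugated with the enoate-bearing carbon; only the O–H bond of 4 is broken, so both stereocentres are retained.

**Step 5 (key step)**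
Reactants: 9 methyl (E)-3-(6-{[(1S,2R)-1-(3,4-dimethoxyphenyl)-2-{[(triisopropylsilyl)oxy]methyl}but-3-en-1-yl]oxy}-5-methoxypyridazin-3-yl)prop-2-enoate
Product: 12 methyl (E)-3-[(2S,3R)-2-(3,4-dimethoxyphenyl)-7-methoxy-3-{[(triisopropylsilyl)oxy]methyl}-2,3-dihydro-1-benzofuran-5-yl]prop-2-enoate, via azo-bridged cycloadduct 10 (not isolated), via 3a,4-dihydrobenzofuran diene 11 (not isolated)
Conditions: o-dichlorobenzene (0.01 M), BHT (5 mol%), 2,6-di-tert-butyl-4-methylpyridine (20 mol%), 190 °C, sealed tube; then 0 °C, DDQ (1.1 equiv)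
Reagents that add atoms: none
Why: Proposed new method: the tethered terminal alkene adds across C3/C6 of the 1,2-diazine in an intramolecular inverse-electron-demand Diels–Alder reaction (three-atom O–C–C tether with two substituents for rotamer acceleration, enoate lowering the diazine LUMO), which forms the C7a–C3a and C5–C4 bonds and hence the six-membered carbocycle and the five-membered O-ring at once; irreversible retro-[4+2] loss of N2 gives diene 11, and DDQ removes hydride from C4 and a proton from C3a to aromatise it faster than it attacks the benzylic ether; no bond to C2 or C3 is made or broken, so the anti array of 4 becomes the trans (2S,3R) ring; the closest known reaction type is the thermal intramolecular Diels–Alder/N2-extrusion of 3-(alkynyloxy)- and 3-(2-allylphenoxy)pyridazines, which gives dihydrobenzofurans and xanthenes.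

**Step 6**
Reactants: 12 methyl (E)-3-[(2S,3R)-2-(3,4-dimethoxyphenyl)-7-methoxy-3-{[(triisopropylsilyl)oxy]methyl}-2,3-dihydro-1-benzofuran-5-yl]prop-2-enoate
Product: 13 (E)-3-[(2S,3R)-2-(3,4-dimethoxyphenyl)-7-methoxy-3-{[(triisopropylsilyl)oxy]methyl}-2,3-dihydro-1-benzofuran-5-yl]prop-2-en-1-ol
Conditions: DIBAL-H (2.5 equiv), CH2Cl2, −78 °C; aq. Rochelle salt
Reagents that add atoms: none
Why: DIBAL-H 1,2-reduction of an α,β-unsaturated ester gives the allylic alcohol with the E-alkene intact, and the TIPS ether, the aryl ethers and both stereocentres are inert at −78 °C.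

**Step 7**
Reactants: 13 (E)-3-[(2S,3R)-2-(3,4-dimethoxyphenyl)-7-methoxy-3-{[(triisopropylsilyl)oxy]methyl}-2,3-dihydro-1-benzofuran-5-yl]prop-2-en-1-ol
Product: 14 hierochin B
Conditions: TBAF (1.2 equiv), THF, 0 °C to rt
Reagents that add atoms: none
Why: Fluoride-driven desilylation (strong Si–F bond) frees the primary alcohol under conditions that do not epimerise C2 or C3 and do not affect the allylic alcohol.

**Compound list**
1 | 3,4-dimethoxybenzaldehyde (veratraldehyde) | COc1ccc(C=O)cc1OC | starting material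
2 | 4-vinyl-1,3-dioxolan-2-one (vinyl ethylene carbonate, racemic) | C=CC1COC(=O)O1 | starting material
3 | (1S,2R)-1-(3,4-dimethoxyphenyl)-2-ethenylpropane-1,3-diol | COc1ccc([C@@H](O)[C@@H](CO)C=C)cc1OC | intermediate
4 | (1S,2R)-1-(3,4-dimethoxyphenyl)-2-{[(triisopropylsilyl)oxy]methyl}but-3-en-1-ol | COc1ccc([C@@H](O)[C@@H](CO[Si](C(C)C)(C(C)C)C(C)C)C=C)cc1OC | intermediate
5 | 3,6-dichloro-4-methoxypyridazine | COc1cc(Cl)nnc1Cl | starting material
6 | methyl acrylate | C=CC(=O)OC | starting material
7 | methyl (E)-3-(6-chloro-5-methoxypyridazin-3-yl)prop-2-enoate | COC(=O)/C=C/c1cc(OC)c(Cl)nn1 | intermediate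
8 | potassium alkoxide of 4 (not isolated) | COc1ccc([C@@H]([O-])[C@@H](CO[Si](C(C)C)(C(C)C)C(C)C)C=C)cc1OC.[K+] | intermediate
9 | methyl (E)-3-(6-{[(1S,2R)-1-(3,4-dimethoxyphenyl)-2-{[(triisopropylsilyl)oxy]methyl}but-3-en-1-yl]oxy}-5-methoxypyridazin-3-yl)prop-2-enoate | COc1ccc([C@@H](Oc2nnc(/C=C/C(=O)OC)cc2OC)[C@@H](CO[Si](C(C)C)(C(C)C)C(C)C)C=C)cc1OC | intermediate
10 | azo-bridged [4+2] adduct, a 2,3-diazabicyclo[2.2.2]octa-2,5-diene fused to the new tetrahydrofuran ring (C2 S, C3 R; the three new centres are transient and left undefined; not isolated) | COc1ccc([C@H]2OC34N=NC(/C=C/C(=O)OC)(C=C3OC)CC4[C@@H]2CO[Si](C(C)C)(C(C)C)C(C)C)cc1OC | intermediate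
11 | methyl (E)-3-[(2S,3R)-2-(3,4-dimethoxyphenyl)-7-methoxy-3-{[(triisopropylsilyl)oxy]methyl}-2,3,3a,4-tetrahydro-1-benzofuran-5-yl]prop-2-enoate (C3a undefined; not isolated) | COc1ccc([C@H]2OC3=C(OC)C=C(/C=C/C(=O)OC)CC3[C@@H]2CO[Si](C(C)C)(C(C)C)C(C)C)cc1OC | intermediate
12 | methyl (E)-3-[(2S,3R)-2-(3,4-dimethoxyphenyl)-7-methoxy-3-{[(triisopropylsilyl)oxy]methyl}-2,3-dihydro-1-benzofuran-5-yl]prop-2-enoate | COc1ccc([C@H]2Oc3c(OC)cc(/C=C/C(=O)OC)cc3[C@@H]2CO[Si](C(C)C)(C(C)C)C(C)C)cc1OC | intermediate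
13 | (E)-3-[(2S,3R)-2-(3,4-dimethoxyphenyl)-7-methoxy-3-{[(triisopropylsilyl)oxy]methyl}-2,3-dihydro-1-benzofuran-5-yl]prop-2-en-1-ol | COc1ccc([C@H]2Oc3c(OC)cc(/C=C/CO)cc3[C@@H]2CO[Si](C(C)C)(C(C)C)C(C)C)cc1OC | intermediate
14 | hierochin B, (E)-3-[(2S,3R)-2-(3,4-dimethoxyphenyl)-3-(hydroxymethyl)-7-methoxy-2,3-dihydro-1-benzofuran-5-yl]prop-2-en-1-ol | COc1ccc([C@H]2Oc3c(OC)cc(/C=C/CO)cc3[C@@H]2CO)cc1OC | target

**Total steps:** 7. **Longest linear sequence:** 6 (steps 1, 2, 4, 5, 6, 7).

**Steps most likely to fail**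

Step 5 carries the highest risk.
- The diazine bears two alkoxy donors and the alkene is unactivated. The cycloaddition may therefore need a temperature at which the electron-rich benzylic ether ionises or eliminates.
- Diene 11 could also aromatise the wrong way, by losing the C7a–O bond.
- The fallback changes the dienophile from alkene to alkyne, the substrate class with the closest precedent. It sets out from 4 and comes back at 12.
- Lemieux–Johnson cleavage of the vinyl group (OsO4 cat., NaIO4, 2,6-lutidine, dioxane/water) gives (2R,3S)-3-(3,4-dimethoxyphenyl)-3-hydroxy-2-{[(triisopropylsilyl)oxy]methyl}propanal F1, which is used crude.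
- Ohira–Bestmann homologation (K2CO3, MeOH, 0 °C) gives (1S,2R)-1-(3,4-dimethoxyphenyl)-2-{[(triisopropylsilyl)oxy]methyl}but-3-yn-1-ol F2.
- O-arylation with 7 (KHMDS, THF) gives methyl (E)-3-(6-{[(1S,2R)-1-(3,4-dimethoxyphenyl)-2-{[(triisopropylsilyl)oxy]methyl}but-3-yn-1-yl]oxy}-5-methoxypyridazin-3-yl)prop-2-enoate F3.
- Thermolysis in o-dichlorobenzene passes through the azo-bridged diene adduct F4. Its loss of N2 is itself the aromatisation, so 12 forms with no diene stage and no oxidant.

Step 4 is second.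
- The hindered secondary alkoxide must attack a carbon flanked by OMe.
- Attack on the ester, on the enoate or at the methoxy-bearing carbon can compete at the temperature needed.
- The fallback changes the electrophile so that substitution is fast at low temperature. It sets out from 7 and comes back at 9.
- Halogen exchange (CsF, DMSO, 80 °C) gives methyl (E)-3-(6-fluoro-5-methoxypyridazin-3-yl)prop-2-enoate F5.
- F5 then takes up alkoxide 8 at −78 to −40 °C to give 9.

Step 3 is third.
- The Heck reaction may go at the wrong chloride, give mixtures, or run on to the bis-adduct.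
- Oxidative addition and SNAr respond to the same electronic bias. If palladium prefers C3, the alkoxide should as well.
- The fallback therefore reverses the order of the two bond formations. It sets out from 5 and comes back at 9.
- Alkoxide 8 is added to 5 (THF, −40 °C to rt, regioisomers separated) to give 3-chloro-6-{[(1S,2R)-1-(3,4-dimethoxyphenyl)-2-{[(triisopropylsilyl)oxy]methyl}but-3-en-1-yl]oxy}-5-methoxypyridazine F6.
- The single remaining C–Cl bond of F6 is then coupled with 6 under the Heck conditions of step 3 to give 9.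

**Further compounds**
F1 | step 5 | (2R,3S)-3-(3,4-dimethoxyphenyl)-3-hydroxy-2-{[(triisopropylsilyl)oxy]methyl}propanal | COc1ccc([C@@H](O)[C@@H](CO[Si](C(C)C)(C(C)C)C(C)C)C=O)cc1OC
F2 | step 5 | (1S,2R)-1-(3,4-dimethoxyphenyl)-2-{[(triisopropylsilyl)oxy]methyl}but-3-yn-1-ol | COc1ccc([C@@H](O)[C@@H](CO[Si](C(C)C)(C(C)C)C(C)C)C#C)cc1OC
F3 | step 5 | methyl (E)-3-(6-{[(1S,2R)-1-(3,4-dimethoxyphenyl)-2-{[(triisopropylsilyl)oxy]methyl}but-3-yn-1-yl]oxy}-5-methoxypyridazin-3-yl)prop-2-enoate | COc1ccc([C@@H](Oc2nnc(/C=C/C(=O)OC)cc2OC)[C@@H](CO[Si](C(C)C)(C(C)C)C(C)C)C#C)cc1OC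
F4 | step 5 | azo-bridged diene adduct (2,3-diazabicyclo[2.2.2]octa-2,5,7-triene fused to the new dihydrofuran ring) | COc1ccc([C@H]2OC34N=NC(/C=C/C(=O)OC)(C=C3OC)C=C4[C@@H]2CO[Si](C(C)C)(C(C)C)C(C)C)cc1OC
F5 | step 4 | methyl (E)-3-(6-fluoro-5-methoxypyridazin-3-yl)prop-2-enoate | COC(=O)/C=C/c1cc(OC)c(F)nn1
F6 | step 3 | 3-chloro-6-{[(1S,2R)-1-(3,4-dimethoxyphenyl)-2-{[(triisopropylsilyl)oxy]methyl}but-3-en-1-yl]oxy}-5-methoxypyridazine | COc1ccc([C@@H](Oc2nnc(Cl)cc2OC)[C@@H](CO[Si](C(C)C)(C(C)C)C(C)C)C=C)cc1OC
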